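## Retrosynthetic overview

1. The last ring formed is the six-membered carbocycle. It is opened at C4a–C5 (chromene numbering: the carbon that carries the pyranone carbonyl and the enol carbon next to the quaternary C6) as a Dieckmann C-acylation. In the precursor the side-chain acid is tied to the C7 oxygen as an enol δ-lactone (temporary ring).
2. Enabling feature: the 2,3-dihydro-4H-pyran-4-one ring is joined through its C6 to the lactone C=C. Its C5–H (α-carbon of the vinylogous ester O1–C6=C5–C4=O) is the far end of the dienolate released when the lactone is cleaved. It sits 1,6 to the ester carbonyl on the quaternary carbon and is held cis to it across that C=C.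
3. The pyranone ring comes from a Baker–Venkataraman acyl shift and cyclodehydration of a 2-methyl-4-oxopentan-2-yl ester. The lactone ring and the propyl-bearing centre come from an NHC-catalysed oxidative annulation of a β-keto ester with (E)-hex-2-enal.
4. The β-keto ester comes from a malonic half-ester, 2,2-dimethyl-1,3-dioxane-4,6-dione and 4-hydroxy-4-methylpentan-2-one. The quaternary centre is set by phase-transfer prenylation of a tert-butyl/2,2-diphenylethyl malonate.
5. The cyclobutane is bought as 3,3-dimethylcyclobutanecarboxylic acid; its two centres come from a rhodium-catalysed asymmetric 1,4-addition of an isopropenylboron to the cyclobutene ester. Ring order: cyclobutane (bought), δ-lactone (temporary), pyranone, carbocycle.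

Key step: step 14

Assumption: the sense of induction in the three catalyst-controlled steps (3, 8 and 12) is taken as drawn; each catalyst is available as both antipodes, and the other antipode would be used if the sense proved opposite.

Abbreviations in names: Cbm = [(1S,2R)-3,3-dimethyl-2-(prop-1-en-2-yl)cyclobutyl]methyl; Dpe = 2,2-diphenylethyl; prenyl = 3-methylbut-2-en-1-yl.

## Route

Step 1
Reactants: 1 3,3-dimethylcyclobutane-1-carboxylic acid
Product: 2 benzyl 3,3-dimethylcyclobutane-1-carboxylate
Conditions: BnBr, K2CO3, DMF, rt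
Reagents that add atoms: benzyl bromide, BrCc1ccccc1
Why: SN2 O-alkylation of the carboxylate (esterification) should give a non-volatile ester for the enolate chemistry that follows; no stereocentre is involved.

Step 2
Reactants: 2 benzyl 3,3-dimethylcyclobutane-1-carboxylate
Product: 4 benzyl 3,3-dimethylcyclobut-1-ene-1-carboxylate, via α-bromo ester 3 (not isolated)
Conditions: LiN(iPr)2, THF, −78 °C; BrCCl2CCl2Br, −78 to 0 °C; then DBU, toluene, 80 °C
Reagents that add atoms: 1,2-dibromo-1,1,2,2-tetrachloroethane, BrC(Cl)(Cl)C(Cl)(Cl)Br (gives the bromine of 3 only; none of its atoms stays in 4)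
Why: α-bromination of the ester enolate followed by E2 dehydrobromination should give the conjugated cyclobutene as one regioisomer, because the two ring CH2 groups are related by symmetry.

Step 3
Reactants: 4 benzyl 3,3-dimethylcyclobut-1-ene-1-carboxylate; 5 4,4,5,5-tetramethyl-2-(prop-1-en-2-yl)-1,3,2-dioxaborolane
Product: 6 benzyl (1R,2R)-3,3-dimethyl-2-(prop-1-en-2-yl)cyclobutane-1-carboxylate (trans)
Conditions: [Rh(C2H4)2Cl]2 (2.5 mol %), (S,S)-2,5-diphenylbicyclo[2.2.2]octa-2,5-diene (5.5 mol %), KOH (0.5 equiv), dioxane/H2O 10:1, 50 °C; then DBU (0.3 equiv), toluene, 60 °C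
Reagents that add atoms: none
Why: Rhodium-catalysed asymmetric 1,4-addition of an alkenylboron to a strained enoate (Hayashi–Miyaura reaction); the chiral diene ligand selects the face of carbometalation at C2 and so sets the isopropenyl-bearing centre, and base equilibration of the epimerisable C1 should leave the more stable trans ester.

Step 4
Reactants: 6 benzyl (1R,2R)-3,3-dimethyl-2-(prop-1-en-2-yl)cyclobutane-1-carboxylate
Product: 7 [(1R,2R)-3,3-dimethyl-2-(prop-1-en-2-yl)cyclobutyl]methanol
Conditions: LiAlH4, Et2O, 0 °C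
Reagents that add atoms: none
Why: Hydride reduction of the ester to the primary alcohol; both ring centres are kept and C1 is no longer epimerisable afterwards.

Step 5
Reactants: 7 [(1R,2R)-3,3-dimethyl-2-(prop-1-en-2-yl)cyclobutyl]methanol
Product: 8 (1R,2R)-1-(iodomethyl)-3,3-dimethyl-2-(prop-1-en-2-yl)cyclobutane
Conditions: I2, PPh3, imidazole, CH2Cl2, 0 °C to rt
Reagents that add atoms: iodine, [I][I]
Why: Appel-type iodination by SN2 at the primary carbon; the ring stereocentres are not touched.

Step 6
Reactants: 9 3-(tert-butoxy)-3-oxopropanoic acid; 10 2,2-diphenylethan-1-ol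
Product: 11 1-tert-butyl 3-(2,2-diphenylethyl) propanedioate
Conditions: EDC·HCl, DMAP (cat.), CH2Cl2, 0 °C to rt
Reagents that add atoms: none
Why: Carbodiimide (Steglich-type) esterification gives a malonate with two distinguishable esters: the tert-butyl ester can be removed without base or protic acid, and the diarylalkyl ester provides the recognition needed in step 8.

Step 7
Reactants: 11 1-tert-butyl 3-(2,2-diphenylethyl) propanedioate; 8 (1R,2R)-1-(iodomethyl)-3,3-dimethyl-2-(prop-1-en-2-yl)cyclobutane
Product: 12 1-tert-butyl 3-(2,2-diphenylethyl) 2-{[(1R,2R)-3,3-dimethyl-2-(prop-1-en-2-yl)cyclobutyl]methyl}propanedioate (both epimers at C2)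
Conditions: NaH, DMF, 0 °C (11 in slight excess); then 8, 50 °C
Reagents that add atoms: none
Why: Malonic ester alkylation (SN2) with the β-branched primary iodide; the new malonate centre forms unselectively, which does not matter because it is deprotonated again in step 8.

Step 8
Reactants: 12 the monoalkylated malonate; 13 1-bromo-3-methylbut-2-ene
Product: 14 1-tert-butyl 3-Dpe (2R)-2-Cbm-2-prenylpropanedioate
Conditions: (R,R)-3,4,5-trifluorophenyl-NAS bromide (C2-symmetric N-spiro bis(binaphthyl)ammonium salt, 5 mol %), 50% aq. KOH, toluene, −40 °C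
Reagents that add atoms: none
Why: Asymmetric phase-transfer C-alkylation of a prochiral α-alkylmalonate enolate with an activated allylic bromide; the enolate reacts as a tight ion pair with the chiral ammonium cation, which blocks one face and sets the quaternary centre under catalyst control.

Step 9
Reactants: 14 1-tert-butyl 3-Dpe (2R)-2-Cbm-2-prenylpropanedioate
Product: 16 (2S)-2-Cbm-3-(2,2-diphenylethoxy)-2-prenyl-3-oxopropanoic acid, via trimethylsilyl ester 15 (not isolated)
Conditions: Me3SiOTf, 2,6-lutidine, CH2Cl2, 0 °C; then pH 5 phosphate buffer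
Reagents that add atoms: trimethylsilyl trifluoromethanesulfonate, C[Si](C)(C)OS(=O)(=O)C(F)(F)F (gives the silyl group of 15 only; none of its atoms stays in 16)
Why: Silyl-triflate-mediated tert-butyl ester cleavage (loss of 2-methylpropene from the silylated ester) under buffered aprotic conditions should spare the prenyl and isopropenyl groups and the primary ester; the quaternary centre is not affected.

Step 10
Reactants: 16 the malonic half-ester; 17 2,2-dimethyl-1,3-dioxane-4,6-dione
Product: 19 Dpe (2S)-2-Cbm-2-[(2,2-dimethyl-4,6-dioxo-1,3-dioxan-5-ylidene)(hydroxy)methyl]-5-methylhex-4-enoate, via acid chloride 18 (not isolated)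
Conditions: 1-chloro-N,N,2-trimethylprop-1-en-1-amine, CH2Cl2, 0 °C to rt; then 17, pyridine, DMAP (cat.), 0 °C to rt
Reagents that add atoms: 1-chloro-N,N,2-trimethylprop-1-en-1-amine, CC(C)=C(Cl)N(C)C (gives the chlorine of 18 only; none of its atoms stays in 19)
Why: Neutral acid chloride formation with the α-chloroenamine, then C-acylation of the acidic dioxanedione, should give the acyl dioxanedione (a masked acylketene) without exposing the alkenes to acid.

Step 11
Reactants: 19 the acyl dioxanedione; 20 4-hydroxy-4-methylpentan-2-one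
Product: 22 5-Dpe 1-(2-methyl-4-oxopentan-2-yl) (4S)-4-Cbm-4-prenyl-3-oxopentanedioate, via acylketene 21 (not isolated)
Conditions: toluene, 20 (3 equiv), 90 °C
Reagents that add atoms: none
Why: Thermal retro-[4+2] fragmentation of the acyl dioxanedione (loss of acetone and CO2) gives an acylketene that the tertiary alcohol traps as the β-keto ester under neutral conditions.

Step 12
Reactants: 22 the β-keto ester; 23 (2E)-hex-2-enal
Product: 24 2-methyl-4-oxopentan-2-yl (4R)-6-[(2S)-2-Cbm-1-(2,2-diphenylethoxy)-5-methyl-1-oxohex-4-en-2-yl]-2-oxo-4-propyl-3,4-dihydro-2H-pyran-5-carboxylate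
Conditions: (5aS,10bR)-2-mesityl-5a,10b-dihydro-4H,6H-indeno[2,1-b][1,2,4]triazolo[4,3-d][1,4]oxazin-2-ium chloride (10 mol %), iPr2NEt (0.3 equiv), 3,3′,5,5′-tetra-tert-butyl-4,4′-diphenoquinone (1.2 equiv), toluene, 4 Å MS, rt
Reagents that add atoms: none
Why: NHC-catalysed oxidative annulation of an enal with a 1,3-dicarbonyl compound: the quinone oxidises the Breslow intermediate to an α,β-unsaturated acyl azolium, the central carbon of the β-keto ester adds in a Michael fashion and the ketone enol oxygen lactonises; the indane-fused triazolium shields one face of the acyl azolium and so sets the propyl-bearing centre (R), independently of the remote quaternary centre.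

Step 13
Reactants: 24 the enol δ-lactone ester
Product: 26 Dpe (2S)-2-Cbm-2-[(4R)-5-(6,6-dimethyl-4-oxo-5,6-dihydro-4H-pyran-2-yl)-2-oxo-4-propyl-3,4-dihydro-2H-pyran-6-yl]-5-methylhex-4-enoate, via hydroxy diketone 25 (not isolated)
Conditions: LiN(SiMe3)2 (1.2 equiv), THF, −78 to −20 °C; AcOH; then TsOH·H2O (0.1 equiv), CH2Cl2, 4 Å MS, 0 °C to rt
Reagents that add atoms: none
Why: Baker–Venkataraman-type O-to-C acyl shift: the kinetic methyl-ketone enolate attacks the ester carbonyl through a six-membered tetrahedral intermediate (the acyl carbon sits on a fully substituted alkene carbon, so no acidic hydrogen can deactivate it), and catalytic acid then closes the freed tertiary hydroxyl onto the only carbonyl in a 1,5-relationship and dehydrates the hemiketal to the 2,3-dihydro-4H-pyran-4-one; no stereocentre is involved.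

Step 14
Reactants: 26 the pyranone-substituted enol δ-lactone
Product: 28 (3R)-3-[(6R)-6-Cbm-5-hydroxy-2,2-dimethyl-6-prenyl-4,7-dioxo-3,4,6,7-tetrahydro-2H-chromen-8-yl]hexanoic acid (CNP0358381.1), via dipotassium dienolate 27 (not isolated)
Conditions: KOSiMe3 (2.2 equiv), THF, 0 to 45 °C; then 1 M HCl to pH 3
Reagents that add atoms: potassium trimethylsilanolate, C[Si](C)(C)[O-].[K+] (its oxygen ends in the carboxylic acid)
Why: Silanolate should cleave only the activated enol δ-lactone (acyl–oxygen fission, then desilylation of the silyl ester by the second equivalent), which frees the side-chain carboxylate and the ketone enolate; this enolate is conjugated through the former lactone C=C into the dihydropyranone, so its remote nucleophilic terminus is the pyranone C5, which attacks the 2,2-diphenylethyl ester on the quaternary carbon, and loss of alkoxide and deprotonation give the stabilised β-triketone enolate as the thermodynamic sink. The closest known reaction type is the Dieckmann (intramolecular Claisen) condensation in its polyketide form, in which the central carbon of a 3,5,7-tricarbonyl ester is C-acylated to an acylphloroglucinol, run here through an extended enolate. The six-membered carbocycle closes in a 6-(enolexo)-exo-trig mode with respect to the pyranone enolate. No stereocentre is created: the quaternary carbon and the propyl-bearing carbon are not touched, and the enolate geometry and any epimers at the enolate carbon converge because that carbon ends sp2. The step needs C- over O-acylation and attack of silanolate at the lactone instead of the ester: every O-acylation mode would give a four- or eight-membered ring while C-attack gives the six-membered ring, and the ester sits on a neopentyl-type carbon while the two equivalents of silanolate are consumed by the lactone.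

## Compound list

1 | 3,3-dimethylcyclobutane-1-carboxylic acid | CC1(C)CC(C(=O)O)C1 | starting material
2 | benzyl 3,3-dimethylcyclobutane-1-carboxylate | CC1(C)CC(C(=O)OCc2ccccc2)C1 | intermediate
3 | benzyl 1-bromo-3,3-dimethylcyclobutane-1-carboxylate | CC1(C)CC(Br)(C(=O)OCc2ccccc2)C1 | intermediate (not isolated)
4 | benzyl 3,3-dimethylcyclobut-1-ene-1-carboxylate | CC1(C)CC(C(=O)OCc2ccccc2)=C1 | intermediate
5 | 4,4,5,5-tetramethyl-2-(prop-1-en-2-yl)-1,3,2-dioxaborolane | CC(=C)B1OC(C)(C)C(C)(C)O1 | starting material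
6 | benzyl (1R,2R)-3,3-dimethyl-2-(prop-1-en-2-yl)cyclobutane-1-carboxylate | C=C(C)[C@H]1[C@H](C(=O)OCc2ccccc2)CC1(C)C | intermediate
7 | [(1R,2R)-3,3-dimethyl-2-(prop-1-en-2-yl)cyclobutyl]methanol | C=C(C)[C@H]1[C@H](CO)CC1(C)C | intermediate
8 | (1R,2R)-1-(iodomethyl)-3,3-dimethyl-2-(prop-1-en-2-yl)cyclobutane | C=C(C)[C@H]1[C@H](CI)CC1(C)C | intermediate
9 | 3-(tert-butoxy)-3-oxopropanoic acid | CC(C)(C)OC(=O)CC(=O)O | starting material
10 | 2,2-diphenylethan-1-ol | OCC(c1ccccc1)c1ccccc1 | starting material
11 | 1-tert-butyl 3-(2,2-diphenylethyl) propanedioate | CC(C)(C)OC(=O)CC(=O)OCC(c1ccccc1)c1ccccc1 | intermediate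
12 | 1-tert-butyl 3-(2,2-diphenylethyl) 2-{[(1R,2R)-3,3-dimethyl-2-(prop-1-en-2-yl)cyclobutyl]methyl}propanedioate (both epimers at C2) | C=C(C)[C@H]1[C@H](CC(C(=O)OCC(c2ccccc2)c2ccccc2)C(=O)OC(C)(C)C)CC1(C)C | intermediate
13 | 1-bromo-3-methylbut-2-ene | CC(C)=CCBr | starting material
14 | 1-tert-butyl 3-(2,2-diphenylethyl) (2R)-2-{[(1S,2R)-3,3-dimethyl-2-(prop-1-en-2-yl)cyclobutyl]methyl}-2-(3-methylbut-2-en-1-yl)propanedioate | C=C(C)[C@H]1[C@H](C[C@](C(=O)OCC(c2ccccc2)c2ccccc2)(CC=C(C)C)C(=O)OC(C)(C)C)CC1(C)C | intermediate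
15 | 2,2-diphenylethyl trimethylsilyl (2R)-2-Cbm-2-prenylpropanedioate | C=C(C)[C@H]1[C@H](C[C@](C(=O)OCC(c2ccccc2)c2ccccc2)(CC=C(C)C)C(=O)O[Si](C)(C)C)CC1(C)C | intermediate (not isolated)
16 | (2S)-2-Cbm-3-(2,2-diphenylethoxy)-2-prenyl-3-oxopropanoic acid | C=C(C)[C@H]1[C@H](C[C@](C(=O)OCC(c2ccccc2)c2ccccc2)(CC=C(C)C)C(=O)O)CC1(C)C | intermediate
17 | 2,2-dimethyl-1,3-dioxane-4,6-dione | CC1(C)OC(=O)CC(=O)O1 | starting material
18 | 2,2-diphenylethyl (2R)-2-(chlorocarbonyl)-2-Cbm-5-methylhex-4-enoate | C=C(C)[C@H]1[C@H](C[C@](C(=O)OCC(c2ccccc2)c2ccccc2)(CC=C(C)C)C(=O)Cl)CC1(C)C | intermediate (not isolated)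
19 | 2,2-diphenylethyl (2S)-2-Cbm-2-[(2,2-dimethyl-4,6-dioxo-1,3-dioxan-5-ylidene)(hydroxy)methyl]-5-methylhex-4-enoate | C=C(C)[C@H]1[C@H](C[C@](C(=O)OCC(c2ccccc2)c2ccccc2)(CC=C(C)C)C(O)=C2C(=O)OC(C)(C)OC2=O)CC1(C)C | intermediate
20 | 4-hydroxy-4-methylpentan-2-one | CC(=O)CC(C)(C)O | starting material
21 | 2,2-diphenylethyl (2S)-2-Cbm-5-methyl-2-(3-oxoprop-2-enoyl)hex-4-enoate (acylketene) | C=C(C)[C@H]1[C@H](C[C@](C(=O)OCC(c2ccccc2)c2ccccc2)(CC=C(C)C)C(=O)C=C=O)CC1(C)C | intermediate (not isolated)
22 | 5-(2,2-diphenylethyl) 1-(2-methyl-4-oxopentan-2-yl) (4S)-4-Cbm-4-prenyl-3-oxopentanedioate | C=C(C)[C@H]1[C@H](C[C@](C(=O)OCC(c2ccccc2)c2ccccc2)(CC=C(C)C)C(=O)CC(=O)OC(C)(C)CC(C)=O)CC1(C)C | intermediate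
23 | (2E)-hex-2-enal | CCC/C=C/C=O | starting material
24 | 2-methyl-4-oxopentan-2-yl (4R)-6-[(2S)-2-Cbm-1-(2,2-diphenylethoxy)-5-methyl-1-oxohex-4-en-2-yl]-2-oxo-4-propyl-3,4-dihydro-2H-pyran-5-carboxylate | C=C(C)[C@H]1[C@H](C[C@](C(=O)OCC(c2ccccc2)c2ccccc2)(CC=C(C)C)C2=C(C(=O)OC(C)(C)CC(C)=O)[C@H](CCC)CC(=O)O2)CC1(C)C | intermediate
25 | 2,2-diphenylethyl (2S)-2-Cbm-2-[(4R)-5-(5-hydroxy-5-methyl-3-oxohexanoyl)-2-oxo-4-propyl-3,4-dihydro-2H-pyran-6-yl]-5-methylhex-4-enoate | C=C(C)[C@H]1[C@H](C[C@](C(=O)OCC(c2ccccc2)c2ccccc2)(CC=C(C)C)C2=C(C(=O)CC(=O)CC(C)(C)O)[C@H](CCC)CC(=O)O2)CC1(C)C | intermediate (not isolated)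
26 | 2,2-diphenylethyl (2S)-2-Cbm-2-[(4R)-5-(6,6-dimethyl-4-oxo-5,6-dihydro-4H-pyran-2-yl)-2-oxo-4-propyl-3,4-dihydro-2H-pyran-6-yl]-5-methylhex-4-enoate | C=C(C)[C@H]1[C@H](C[C@](C(=O)OCC(c2ccccc2)c2ccccc2)(CC=C(C)C)C2=C(C3=CC(=O)CC(C)(C)O3)[C@H](CCC)CC(=O)O2)CC1(C)C | intermediate
27 | dipotassium salt of the ring-opened lactone of 26 (ketone enolate and side-chain carboxylate; 2,2-diphenylethyl ester intact) | [K+].[K+].C=C(C)[C@H]1[C@H](C[C@](C(=O)OCC(c2ccccc2)c2ccccc2)(CC=C(C)C)/C([O-])=C(/[C@H](CCC)CC(=O)[O-])C2=CC(=O)CC(C)(C)O2)CC1(C)C | intermediate (not isolated)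
28 | (3R)-3-[(6R)-6-{[(1S,2R)-3,3-dimethyl-2-(prop-1-en-2-yl)cyclobutyl]methyl}-5-hydroxy-2,2-dimethyl-6-(3-methylbut-2-en-1-yl)-4,7-dioxo-3,4,6,7-tetrahydro-2H-chromen-8-yl]hexanoic acid | C=C(C)[C@H]1[C@H](C[C@]2(CC=C(C)C)C(=O)C([C@H](CCC)CC(=O)O)=C3OC(C)(C)CC(=O)C3=C2O)CC1(C)C | target

## Step count and risks

Total steps: 14. Longest linear sequence: 13 steps (steps 1 to 5, then 7 to 14).

Three steps most likely to fail:

**Step 12.** Ring closure of the hindered ketone enol onto the acyl azolium may be slow. Under the basic conditions, intramolecular aldol condensation between the active methylene and the pendant methyl ketone may compete, and facial control may be insufficient. The fallback sets out from 22 (with 23) and makes the carbon–carbon bond under weakly acidic iminium catalysis. The antipode of 2-[diphenyl(trimethylsilyloxy)methyl]pyrrolidine that gives the (R) centre, with benzoic acid in toluene at 0 °C, should give the Michael adduct, which closes through the ketone enol to the cyclic hemiacetal (lactol) F1. Oxidation of the lactol with TEMPO and PhI(OAc)2 in CH2Cl2 returns to the route at 24.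

**Step 3.** Carbometalation at the ring carbon next to the gem-dimethyl group may be slow, so that protodeboronation outruns addition, or facial selectivity may be poor. The fallback sets out from 4 and uses a racemic copper-catalysed conjugate addition followed by a classical resolution. Isopropenylmagnesium bromide with CuBr·SMe2 (cat.) and Me3SiCl in THF at −40 °C, followed by DBU equilibration, should give the racemic trans benzyl ester F2. Saponification with LiOH gives the racemic trans acid F3. Fractional crystallisation with 1-phenylethylamine (whichever antipode gives the less soluble salt of the wanted acid) gives the diastereomerically pure salt F4. Acidification frees the (1R,2R)-acid F5, and LiAlH4 reduction returns to the route at 7.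

**Step 14.** C-acylation at the neopentyl-type ester may be slow, so that cleavage of that ester by silanolate or decay of the dienolate competes. The fallback sets out from 26 and separates lactone opening from ring closure. NaOMe in MeOH at 0 °C opens the lactone to the open-chain keto methyl ester F6. A Lewis-acid-mediated soft-enolisation Dieckmann condensation (TiCl4, Bu3N, CH2Cl2, −78 to 0 °C) then closes the carbocycle on the neutral substrate to give the methyl ester F7 of the target. Saponification with LiOH in THF/H2O, followed by acidification to pH 3, returns to the route at 28.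

## Further compounds

F1 | step 12 | 2-methyl-4-oxopentan-2-yl (4R)-6-[(2S)-2-Cbm-1-(2,2-diphenylethoxy)-5-methyl-1-oxohex-4-en-2-yl]-2-hydroxy-4-propyl-3,4-dihydro-2H-pyran-5-carboxylate (lactol, both anomers) | C=C(C)[C@H]1[C@H](C[C@](C(=O)OCC(c2ccccc2)c2ccccc2)(CC=C(C)C)C2=C(C(=O)OC(C)(C)CC(C)=O)[C@H](CCC)CC(O)O2)CC1(C)C
F2 | step 3 | racemic benzyl trans-3,3-dimethyl-2-(prop-1-en-2-yl)cyclobutane-1-carboxylate | C=C(C)[C@H]1[C@H](C(=O)OCc2ccccc2)CC1(C)C.C=C(C)[C@@H]1[C@@H](C(=O)OCc2ccccc2)CC1(C)C
F3 | step 3 | racemic trans-3,3-dimethyl-2-(prop-1-en-2-yl)cyclobutane-1-carboxylic acid | C=C(C)[C@H]1[C@H](C(=O)O)CC1(C)C.C=C(C)[C@@H]1[C@@H](C(=O)O)CC1(C)C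
F4 | step 3 | 1-phenylethylammonium (1R,2R)-3,3-dimethyl-2-(prop-1-en-2-yl)cyclobutane-1-carboxylate (hand of the amine not drawn) | C=C(C)[C@H]1[C@H](C(=O)[O-])CC1(C)C.CC([NH3+])c1ccccc1
F5 | step 3 | (1R,2R)-3,3-dimethyl-2-(prop-1-en-2-yl)cyclobutane-1-carboxylic acid | C=C(C)[C@H]1[C@H](C(=O)O)CC1(C)C
F6 | step 14 | 1-(2,2-diphenylethyl) 7-methyl (2S,5R)-2-Cbm-4-(6,6-dimethyl-4-oxo-5,6-dihydro-4H-pyran-2-yl)-2-prenyl-3-oxo-5-propylheptanedioate (both epimers at C4) | C=C(C)[C@H]1[C@H](C[C@](C(=O)OCC(c2ccccc2)c2ccccc2)(CC=C(C)C)C(=O)C([C@H](CCC)CC(=O)OC)C2=CC(=O)CC(C)(C)O2)CC1(C)C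
F7 | step 14 | methyl (3R)-3-[(6R)-6-Cbm-5-hydroxy-2,2-dimethyl-6-prenyl-4,7-dioxo-3,4,6,7-tetrahydro-2H-chromen-8-yl]hexanoate | C=C(C)[C@H]1[C@H](C[C@]2(CC=C(C)C)C(=O)C([C@H](CCC)CC(=O)OC)=C3OC(C)(C)CC(=O)C3=C2O)CC1(C)C
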